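**Strategy.** Ring A (the 4-bromo-3,3-dimethylcyclohexanol ring) is opened at C4–C5, the bond between the bromine-bearing carbon and its ring CH2 neighbour. C4 lies next to the quaternary carbon C3 and 1,4 to the carbinol carbon C1, so it is carried as a CHBr2 group: its lithium dibromocarbenoid is alkylated 6-exo-tet by the C5 iodide of an open-chain iodo ketal. One operation closes ring A and leaves a CBr2 group, from which axial hydrogen-atom transfer, steered by C1, later keeps the equatorial bromine. The hydrindane arises from an asymmetric trimethylenemethane (3+2) cycloaddition and a 6-endo radical cyclization; a syn-selective titanium aldol joins the halves.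

Key step: step 6

Atom labels used below: ring A = C1 (carbinol carbon), C2, C3 (CMe2), C4 (CHBr), C5, C6; C7 = carbinol carbon between the rings; hydrindane = C8 (CH bearing C7), C9 (CHOH), C10, C11 (ring-fusion C–CH3), C12 (CHBr), C13, C14, C15 (C(OH)CH3), C16 (ring-fusion CH).

Remark on the chemistry: in step 11 the ligand antipode that leads to the (1S,2S) adduct is the one used; which antipode this is has to be found by experiment.

Step 1
Reactants: 1 methyl 3,3-dimethylpent-4-enoate
Product: 3 methyl 3,3-dimethyl-4-oxobutanoate, via secondary ozonide 2 (not isolated)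
Conditions: O3, CH2Cl2, −78 °C; then Me2S, −78 °C to rt
Reagents that add atoms: ozone, [O-][O+]=O
Why: Ozonolysis of the monosubstituted alkene with reductive work-up should give the neopentyl aldehyde; no stereocenter is formed.

Step 2
Reactants: 3 methyl 3,3-dimethyl-4-oxobutanoate
Product: 4 methyl 4,4-dibromo-3,3-dimethylbutanoate
Conditions: P(OPh)3, Br2, CH2Cl2, −78 °C to rt
Reagents that add atoms: bromine, BrBr
Why: Deoxygenative gem-dibromination of a non-enolisable aldehyde by the phosphite–bromine reagent runs through an α-bromo oxyphosphonium ion and should leave the ester untouched; no stereocenter.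

Step 3
Reactants: 4 methyl 4,4-dibromo-3,3-dimethylbutanoate
Product: 5 4,4-dibromo-N-methoxy-N,3,3-trimethylbutanamide
Conditions: MeNHOMe·HCl, AlMe3, CH2Cl2, 0 °C to rt
Reagents that add atoms: N,O-dimethylhydroxylamine hydrochloride, CNOC.Cl
Why: Aminolysis of the methyl ester by the aluminium amide (Weinreb amide formation) should proceed without touching the gem-dibromide; no stereocenter.

Step 4
Reactants: 5 4,4-dibromo-N-methoxy-N,3,3-trimethylbutanamide
Product: 7 6,6-dibromo-5,5-dimethylhex-1-en-3-one, via magnesium alkoxide 6 (not isolated)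
Conditions: CH2=CHMgBr, THF, −78 to 0 °C; inverse quench into cold 1 M HCl
Reagents that add atoms: vinylmagnesium bromide, C=C[Mg]Br
Why: Single addition of the Grignard reagent to the Weinreb amide gives a stable chelate that releases the vinyl ketone only on acidic quench; no stereocenter.

Step 5
Reactants: 7 6,6-dibromo-5,5-dimethylhex-1-en-3-one
Product: 9 2-(3,3-dibromo-2,2-dimethylpropyl)-2-(2-iodoethyl)-1,3-dioxolane, via iodo silyl enol ether 8 (not isolated)
Conditions: Me3SiI, MeCN, −40 °C; then HOCH2CH2OH, −40 °C to rt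
Reagents that add atoms: iodotrimethylsilane, C[Si](C)(C)I; ethylene glycol, OCCO
Why: Conjugate addition of iodotrimethylsilane to the enone and ketalisation of the resulting silyl enol ether in the same flask should give the β-iodo ketal, which places the C5 leaving group and masks the enolisable ketone; no stereocenter.

Step 6
Reactants: 9 2-(3,3-dibromo-2,2-dimethylpropyl)-2-(2-iodoethyl)-1,3-dioxolane
Product: 11 8,8-dibromo-7,7-dimethyl-1,4-dioxaspiro[4.5]decane, via lithium carbenoid 10 (not isolated)
Conditions: LiN(iPr)2 (1.2 equiv), THF/DMPU, −95 °C, then −60 °C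
Reagents that add atoms: none
Why: Lithium diisopropylamide removes the only acidic proton of 9, that of the CHBr2 group, and the resulting α,α-dibromoalkyllithium carbenoid displaces iodide at C5 in an intramolecular SN2 reaction that forms the C4–C5 bond. The closest known reaction type is the alkylation of lithium dihalocarbenoids (LiCHBr2, RCBr2Li) with primary alkyl iodides. Ring A closes in the 6-exo-tet mode, helped by the gem-dimethyl (Thorpe–Ingold) effect of C3. No stereocenter is formed, since C4 becomes CBr2 and C1 is a symmetric ketal; the C4 configuration is set later, in step 9, under control of C1. The step needs deprotonation to win over attack of the base on the primary iodide and ring closure to win over α-elimination of the carbenoid, which the hindered amide base, the very low temperature, the polar cosolvent and the intramolecular six-membered closure should secure.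

Step 7
Reactants: 11 8,8-dibromo-7,7-dimethyl-1,4-dioxaspiro[4.5]decane
Product: 12 4,4-dibromo-3,3-dimethylcyclohexan-1-one
Conditions: 1 M HCl, acetone, rt
Reagents that add atoms: water, O
Why: Acid-catalysed ketal hydrolysis frees the ketone under non-basic conditions, so the γ,γ-dibromo ketone cannot close a cyclopropane through its enolate; no stereocenter.

Step 8
Reactants: 12 4,4-dibromo-3,3-dimethylcyclohexan-1-one; 13 (R)-methyl p-tolyl sulfoxide
Product: 16 triethyl{[(1R)-4,4-dibromo-3,3-dimethyl-1-{[(R)-4-methylbenzenesulfinyl]methyl}cyclohexyl]oxy}silane, via lithiated sulfoxide 14 (not isolated), via lithium alkoxide 15 (not isolated)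
Conditions: 13, LiN(iPr)2, THF, −78 °C; then 12, −78 °C; then Et3SiCl, DMAP, −78 °C to rt; separation of the two C1 diastereomers by chromatography
Reagents that add atoms: chlorotriethylsilane, CC[Si](CC)(CC)Cl
Why: Addition of the α-sulfinyl carbanion to the achiral ketone creates C1 in both configurations, but the enantiopure sulfur center makes the two adducts diastereomers, so the (1R) isomer can be isolated after silylation (resolution by a covalent auxiliary that also delivers C7).

Step 9
Reactants: 16 triethyl{[(1R)-4,4-dibromo-3,3-dimethyl-1-{[(R)-4-methylbenzenesulfinyl]methyl}cyclohexyl]oxy}silane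
Product: 17 triethyl{[(1R,4S)-4-bromo-3,3-dimethyl-1-{[(R)-4-methylbenzenesulfinyl]methyl}cyclohexyl]oxy}silane
Conditions: Bu3SnH (1.05 equiv), Et3B, air, toluene, −78 °C
Reagents that add atoms: none
Why: Radical chain reduction removes one bromine of the gem-dibromide; in the chair that keeps the C1 oxygen axial and the C7 arm equatorial, the α-bromo radical at C4 should take hydrogen axially, anti to the axial C3 methyl, leaving bromine equatorial and cis to the C1 oxygen (sets C4).

Step 10
Reactants: 17 triethyl{[(1R,4S)-4-bromo-3,3-dimethyl-1-{[(R)-4-methylbenzenesulfinyl]methyl}cyclohexyl]oxy}silane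
Product: 19 (1R,4S)-4-bromo-3,3-dimethyl-1-[(triethylsilyl)oxy]cyclohexane-1-carbaldehyde, via trifluoroacetoxy sulfide 18 (not isolated)
Conditions: (CF3CO)2O, 2,4,6-collidine, MeCN, 0 °C; then aq. NaHCO3, rt
Reagents that add atoms: trifluoroacetic anhydride, O=C(OC(=O)C(F)(F)F)C(F)(F)F; water, O
Why: Pummerer rearrangement of the sulfoxide and hydrolysis of the O,S-acetal should unmask the C7 aldehyde and remove the auxiliary without touching C1 or C4.

Step 11
Reactants: 20 ethyl (E)-3-methyl-4-oxobut-2-enoate; 21 2-[(trimethylsilyl)methyl]prop-2-en-1-yl acetate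
Product: 22 ethyl (1S,2S)-2-formyl-2-methyl-4-methylidenecyclopentane-1-carboxylate
Conditions: Pd(dba)2 (5 mol %), trans-2,5-di(2-naphthyl)pyrrolidine BINOL phosphoramidite (10 mol %; BINOL and pyrrolidine of like configuration, used as whichever enantiomer delivers the (1S,2S) adduct), toluene, 0 °C to rt
Reagents that add atoms: none
Why: Palladium-catalysed trimethylenemethane (3+2) cycloaddition to the doubly activated E-alkene should carry the E geometry into the trans relation of formyl and ester groups (C11, C16), while the chiral phosphoramidite selects the alkene face and so sets both centers in the absolute sense.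

Step 12
Reactants: 22 ethyl (1S,2S)-2-formyl-2-methyl-4-methylidenecyclopentane-1-carboxylate
Product: 23 ethyl (1S,2S)-2-(dibromomethyl)-2-methyl-4-methylidenecyclopentane-1-carboxylate
Conditions: P(OPh)3, Br2, CH2Cl2, −78 °C to rt
Reagents that add atoms: bromine, BrBr
Why: The same deoxygenative gem-dibromination as in step 2; bromine is bound as the halophosphonium salt before the aldehyde is added, so the exocyclic alkene should be spared, and C11 and C16 are untouched.

Step 13
Reactants: 23 ethyl (1S,2S)-2-(dibromomethyl)-2-methyl-4-methylidenecyclopentane-1-carboxylate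
Product: 24 (1S,2S)-2-(dibromomethyl)-N-methoxy-N,2-dimethyl-4-methylidenecyclopentane-1-carboxamide
Conditions: MeNHOMe·HCl, AlMe3, CH2Cl2, 0 °C to rt
Reagents that add atoms: N,O-dimethylhydroxylamine hydrochloride, CNOC.Cl
Why: Weinreb amide formation under Lewis acidic, non-basic conditions should keep the epimerisable C16 center intact.

Step 14
Reactants: 24 (1S,2S)-2-(dibromomethyl)-N-methoxy-N,2-dimethyl-4-methylidenecyclopentane-1-carboxamide
Product: 26 1-[(1S,2S)-2-(dibromomethyl)-2-methyl-4-methylidenecyclopentyl]prop-2-en-1-one, via magnesium alkoxide 25 (not isolated)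
Conditions: CH2=CHMgBr, THF, −78 to 0 °C; inverse quench into cold 1 M HCl
Reagents that add atoms: vinylmagnesium bromide, C=C[Mg]Br
Why: Single Grignard addition to the Weinreb amide gives the vinyl ketone; the acyl group stays trans to the bulky CHBr2 group, which is also the thermodynamically preferred arrangement at C16.

Step 15
Reactants: 26 1-[(1S,2S)-2-(dibromomethyl)-2-methyl-4-methylidenecyclopentyl]prop-2-en-1-one
Product: 27 (3aS,7S,7aS)-7-bromo-7a-methyl-2-methylideneoctahydro-4H-inden-4-one
Conditions: Bu3SnH (1.05 equiv, syringe pump), AIBN, benzene, 80 °C, 0.005 M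
Reagents that add atoms: none
Why: Tin hydride-mediated reductive radical cyclization: the α-bromo radical at C12 adds 6-endo-trig to the terminal carbon of the vinyl ketone (attack on the acceptor α-carbon is disfavoured) and the α-keto radical is reduced; the trans arms of 26 fix the trans ring fusion and the C–Br bond is expected to take the equatorial position of the chair-like transition state, cis to the angular methyl, any C12 epimer being removed by chromatography.

Step 16
Reactants: 27 (3aS,7S,7aS)-7-bromo-7a-methyl-2-methylideneoctahydro-4H-inden-4-one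
Product: 29 {[(3aS,4R,7S,7aS)-7-bromo-4,7a-dimethyl-2-methylideneoctahydro-1H-inden-4-yl]oxy}triethylsilane, via cerium alkoxide 28 (not isolated)
Conditions: MeLi, CeCl3, THF, −78 °C; then Et3SiOTf, 2,6-lutidine, −78 to 0 °C
Reagents that add atoms: methyllithium, C[Li]; triethylsilyl trifluoromethanesulfonate, CC[Si](CC)(CC)OS(=O)(=O)C(F)(F)F
Why: The non-basic organocerium reagent should add to the C15 ketone from the equatorial direction, because the axial face is blocked by the 1,3-diaxial angular methyl, giving the axial alkoxide (sets C15) that is silylated in the same flask.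

Step 17
Reactants: 29 {[(3aS,4R,7S,7aS)-7-bromo-4,7a-dimethyl-2-methylideneoctahydro-1H-inden-4-yl]oxy}triethylsilane
Product: 31 (3aS,4S,7R,7aS)-4-bromo-3a,7-dimethyl-7-[(triethylsilyl)oxy]octahydro-2H-inden-2-one, via secondary ozonide 30 (not isolated)
Conditions: O3, CH2Cl2, −78 °C; then Me2S, −78 °C to rt
Reagents that add atoms: ozone, [O-][O+]=O
Why: Ozonolysis of the exocyclic alkene unveils the C9 ketone; the bromide and the silyl ether are inert and no stereocenter changes.

Step 18
Reactants: 31 (3aS,4S,7R,7aS)-4-bromo-3a,7-dimethyl-7-[(triethylsilyl)oxy]octahydro-2H-inden-2-one; 19 (1R,4S)-4-bromo-3,3-dimethyl-1-[(triethylsilyl)oxy]cyclohexane-1-carbaldehyde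
Product: 34 syn-aldol adduct (β-hydroxy ketone), via lithium enolate 32 (not isolated), via titanium enolate 33 (not isolated)
Conditions: LiN(iPr)2, THF, −78 °C; ClTi(OiPr)3, −78 to −40 °C; then 19, −78 °C
Reagents that add atoms: none
Why: Kinetic deprotonation should occur at C8, whose β-face hydrogen lies next to H-16, and not at C10, which is flanked on both faces by the angular methyl and C12; the triisopropoxytitanium enolate then adds to the aldehyde on the same open β face (sets C8) through the boat-type transition state that makes cyclic E-enolates syn-selective (sets C7).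

Step 19
Reactants: 34 syn-aldol adduct (β-hydroxy ketone)
Product: 36 bis(triethylsilyl) ether of the target, via boron chelate 35 (not isolated)
Conditions: Et2BOMe, THF/MeOH, −78 °C; NaBH4; MeOH co-evaporation
Reagents that add atoms: none
Why: Narasaka–Prasad reduction: external hydride attacks the six-membered boron chelate of the β-hydroxy ketone anti to the C8 substituent and should give the syn-1,3-diol (sets C9).

Step 20
Reactants: 36 bis(triethylsilyl) ether of the target
Product: 37 (1S,2R,3aS,4S,7R,7aS)-4-bromo-1-{(R)-[(1R,4S)-4-bromo-1-hydroxy-3,3-dimethylcyclohexyl](hydroxy)methyl}-3a,7-dimethyloctahydro-1H-indene-2,7-diol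
Conditions: HF·pyridine, THF, 0 °C to rt
Reagents that add atoms: none
Why: Fluoride cleaves both tertiary triethylsilyl ethers under mildly acidic conditions that should not touch the secondary bromides or the triol.

**Compound list**

1 | methyl 3,3-dimethylpent-4-enoate | COC(=O)CC(C)(C)C=C | starting material
2 | secondary ozonide of 1, methyl 3-methyl-3-(1,2,4-trioxolan-3-yl)butanoate | COC(=O)CC(C)(C)C1OCOO1 | intermediate (not isolated)
3 | methyl 3,3-dimethyl-4-oxobutanoate | COC(=O)CC(C)(C)C=O | intermediate
4 | methyl 4,4-dibromo-3,3-dimethylbutanoate | COC(=O)CC(C)(C)C(Br)Br | intermediate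
5 | 4,4-dibromo-N-methoxy-N,3,3-trimethylbutanamide | CON(C)C(=O)CC(C)(C)C(Br)Br | intermediate
6 | bromomagnesium alkoxide, tetrahedral vinyl adduct of 5 | C=CC(O[Mg]Br)(N(C)OC)CC(C)(C)C(Br)Br | intermediate (not isolated)
7 | 6,6-dibromo-5,5-dimethylhex-1-en-3-one | C=CC(=O)CC(C)(C)C(Br)Br | intermediate
8 | [(6,6-dibromo-1-iodo-5,5-dimethylhex-2-en-3-yl)oxy]trimethylsilane | C[Si](C)(C)OC(=CCI)CC(C)(C)C(Br)Br | intermediate (not isolated)
9 | 2-(3,3-dibromo-2,2-dimethylpropyl)-2-(2-iodoethyl)-1,3-dioxolane | BrC(Br)C(C)(C)CC1(CCI)OCCO1 | intermediate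
10 | lithium carbenoid, {1,1-dibromo-3-[2-(2-iodoethyl)-1,3-dioxolan-2-yl]-2,2-dimethylpropyl}lithium | [Li]C(Br)(Br)C(C)(C)CC1(CCI)OCCO1 | intermediate (not isolated)
11 | 8,8-dibromo-7,7-dimethyl-1,4-dioxaspiro[4.5]decane | CC1(C)CC2(CCC1(Br)Br)OCCO2 | intermediate
12 | 4,4-dibromo-3,3-dimethylcyclohexan-1-one | CC1(C)CC(=O)CCC1(Br)Br | intermediate
13 | (R)-methyl p-tolyl sulfoxide, (R)-1-methanesulfinyl-4-methylbenzene | C[S@@](=O)c1ccc(C)cc1 | starting material
14 | lithiated sulfoxide, {[(R)-4-methylbenzenesulfinyl]methyl}lithium | [Li]C[S@@](=O)c1ccc(C)cc1 | intermediate (not isolated)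
15 | lithium (1R)-4,4-dibromo-3,3-dimethyl-1-{[(R)-4-methylbenzenesulfinyl]methyl}cyclohexan-1-olate, formed together with its (1S) diastereomer | CC1(C)C[C@@](O[Li])(C[S@@](=O)c2ccc(C)cc2)CCC1(Br)Br | intermediate (not isolated)
16 | triethyl{[(1R)-4,4-dibromo-3,3-dimethyl-1-{[(R)-4-methylbenzenesulfinyl]methyl}cyclohexyl]oxy}silane | CC1(C)C[C@@](O[Si](CC)(CC)CC)(C[S@@](=O)c2ccc(C)cc2)CCC1(Br)Br | intermediate
17 | triethyl{[(1R,4S)-4-bromo-3,3-dimethyl-1-{[(R)-4-methylbenzenesulfinyl]methyl}cyclohexyl]oxy}silane, Br cis to the C1 oxygen | CC1(C)C[C@@](O[Si](CC)(CC)CC)(C[S@@](=O)c2ccc(C)cc2)CC[C@@H]1Br | intermediate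
18 | [(1R,4S)-4-bromo-3,3-dimethyl-1-(triethylsilyloxy)cyclohexyl](p-tolylsulfanyl)methyl trifluoroacetate | CC1(C)C[C@@](O[Si](CC)(CC)CC)(C(OC(=O)C(F)(F)F)Sc2ccc(C)cc2)CC[C@@H]1Br | intermediate (not isolated)
19 | (1R,4S)-4-bromo-3,3-dimethyl-1-[(triethylsilyl)oxy]cyclohexane-1-carbaldehyde | CC1(C)C[C@@](O[Si](CC)(CC)CC)(C=O)CC[C@@H]1Br | intermediate
20 | ethyl (E)-3-methyl-4-oxobut-2-enoate | CCOC(=O)/C=C(C)/C=O | starting material
21 | 2-[(trimethylsilyl)methyl]prop-2-en-1-yl acetate | CC(=O)OCC(=C)C[Si](C)(C)C | starting material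
22 | ethyl (1S,2S)-2-formyl-2-methyl-4-methylidenecyclopentane-1-carboxylate, formyl and ester trans | C=C1C[C@](C)(C=O)[C@@H](C(=O)OCC)C1 | intermediate
23 | ethyl (1S,2S)-2-(dibromomethyl)-2-methyl-4-methylidenecyclopentane-1-carboxylate | C=C1C[C@](C)(C(Br)Br)[C@@H](C(=O)OCC)C1 | intermediate
24 | (1S,2S)-2-(dibromomethyl)-N-methoxy-N,2-dimethyl-4-methylidenecyclopentane-1-carboxamide | C=C1C[C@](C)(C(Br)Br)[C@@H](C(=O)N(C)OC)C1 | intermediate
25 | bromomagnesium alkoxide, tetrahedral vinyl adduct of 24 | C=C1C[C@](C)(C(Br)Br)[C@@H](C(O[Mg]Br)(C=C)N(C)OC)C1 | intermediate (not isolated)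
26 | 1-[(1S,2S)-2-(dibromomethyl)-2-methyl-4-methylidenecyclopentyl]prop-2-en-1-one | C=C1C[C@](C)(C(Br)Br)[C@@H](C(=O)C=C)C1 | intermediate
27 | (3aS,7S,7aS)-7-bromo-7a-methyl-2-methylideneoctahydro-4H-inden-4-one, trans-fused, Br equatorial and cis to the angular methyl | C=C1C[C@]2(C)[C@@H](Br)CCC(=O)[C@H]2C1 | intermediate
28 | dichlorocerium (3aS,4R,7S,7aS)-7-bromo-4,7a-dimethyl-2-methylideneoctahydro-1H-inden-4-olate | C=C1C[C@]2(C)[C@@H](Br)CC[C@@](C)(O[Ce](Cl)Cl)[C@H]2C1 | intermediate (not isolated)
29 | {[(3aS,4R,7S,7aS)-7-bromo-4,7a-dimethyl-2-methylideneoctahydro-1H-inden-4-yl]oxy}triethylsilane | C=C1C[C@]2(C)[C@@H](Br)CC[C@@](C)(O[Si](CC)(CC)CC)[C@H]2C1 | intermediate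
30 | secondary ozonide of 29, spiro-1,2,4-trioxolane at C9 | C1OOC2(O1)C[C@]3(C)[C@@H](Br)CC[C@@](C)(O[Si](CC)(CC)CC)[C@H]3C2 | intermediate (not isolated)
31 | (3aS,4S,7R,7aS)-4-bromo-3a,7-dimethyl-7-[(triethylsilyl)oxy]octahydro-2H-inden-2-one | O=C1C[C@]2(C)[C@@H](Br)CC[C@@](C)(O[Si](CC)(CC)CC)[C@H]2C1 | intermediate
32 | lithium enolate of 31 toward C8 | [Li]OC1=C[C@@H]2[C@](C)(O[Si](CC)(CC)CC)CC[C@H](Br)[C@@]2(C)C1 | intermediate (not isolated)
33 | triisopropoxytitanium enolate of 31 toward C8 | CC(C)O[Ti](OC(C)C)(OC(C)C)OC1=C[C@@H]2[C@](C)(O[Si](CC)(CC)CC)CC[C@H](Br)[C@@]2(C)C1 | intermediate (not isolated)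
34 | syn-aldol adduct, (1R,3aS,4S,7R,7aS)-4-bromo-1-{(R)-[(1R,4S)-4-bromo-3,3-dimethyl-1-(triethylsilyloxy)cyclohexyl](hydroxy)methyl}-3a,7-dimethyl-7-(triethylsilyloxy)octahydro-2H-inden-2-one (C8 arranged in space as in 37) | CC1(C)C[C@@](O[Si](CC)(CC)CC)([C@H](O)[C@@H]2C(=O)C[C@]3(C)[C@@H](Br)CC[C@@](C)(O[Si](CC)(CC)CC)[C@@H]23)CC[C@@H]1Br | intermediate
35 | diethylborinate (boron chelate) of 34 at the C7 oxygen | CC1(C)C[C@@](O[Si](CC)(CC)CC)([C@H](OB(CC)CC)[C@@H]2C(=O)C[C@]3(C)[C@@H](Br)CC[C@@](C)(O[Si](CC)(CC)CC)[C@@H]23)CC[C@@H]1Br | intermediate (not isolated)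
36 | bis(triethylsilyl) ether of the target at the C1 and C15 oxygens, (1S,2R,3aS,4S,7R,7aS) hydrindane, (R) at C7, (1R,4S) ring A | CC1(C)C[C@@](O[Si](CC)(CC)CC)([C@H](O)[C@@H]2[C@H](O)C[C@]3(C)[C@@H](Br)CC[C@@](C)(O[Si](CC)(CC)CC)[C@@H]23)CC[C@@H]1Br | intermediate
37 | (1S,2R,3aS,4S,7R,7aS)-4-bromo-1-{(R)-[(1R,4S)-4-bromo-1-hydroxy-3,3-dimethylcyclohexyl](hydroxy)methyl}-3a,7-dimethyloctahydro-1H-indene-2,7-diol | CC1(C)C[C@@](O)([C@H](O)[C@@H]2[C@H](O)C[C@]3(C)[C@@H](Br)CC[C@@](C)(O)[C@@H]23)CC[C@@H]1Br | target

**Step count.** Total: 20 steps. Longest linear sequence: 13 steps (steps 1–10, then 18–20).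

**Steps most likely to fail**

Step 6 (key step). α-Elimination of the carbenoid, or loss of HI from the iodoethyl arm under the amide base, may outrun ring closure. The fallback keeps the same C4–C5 disconnection but uses a radical instead of an anion. It sets out from 7: Bu3SnH added slowly with AIBN in benzene at 80 °C generates the α-bromoalkyl radical at C4, which adds 6-endo-trig to C5 of the vinyl ketone and, after reduction of the α-keto radical, should give racemic 4-bromo-3,3-dimethylcyclohexan-1-one F1. Addition of lithiated 13 with in situ silylation as in step 8, and separation of the stereoisomers, comes back to the route at 17. In this variant C4 is formed without control and the C1/C4 relation rests only on the weak equatorial preference of bromine, so more material is lost at the separation.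

Step 11. The ligand may discriminate the alkene faces insufficiently, or the cycloaddition may compete at the aldehyde C=O. The fallback replaces catalyst control by a resolution. It sets out from 20 and 21: cycloaddition with Pd(OAc)2 and P(OiPr)3 in THF should give racemic trans ethyl 2-formyl-2-methyl-4-methylidenecyclopentane-1-carboxylate F2. Condensation with (1R,2R)-N,N'-dimethylcyclohexane-1,2-diamine gives two diastereomeric aminals; the aminal of the (1S,2S) aldehyde F3 is separated by chromatography and hydrolysed with aqueous acetic acid, which comes back to the route at 22.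

Step 15. The C–Br bond may take the axial position in the ring-closing transition state, giving the C12 epimer. The fallback sets C12 after ring closure, as in ring A. It sets out from 26: Me3SiI then ethylene glycol gives 2-[(1S,2S)-2-(dibromomethyl)-2-methyl-4-methylidenecyclopentyl]-2-(2-iodoethyl)-1,3-dioxolane F4. LiN(iPr)2 at −95 °C closes the six-membered ring by carbenoid alkylation (C12–C13) to the ethylene ketal of (3aS,7aS)-7,7-dibromo-7a-methyl-2-methylideneoctahydro-4H-inden-4-one F5. Bu3SnH with Et3B and air at −78 °C removes one bromine with axial hydrogen transfer anti to the axial angular methyl, to give the ethylene ketal of 27 F6. Aqueous HCl in acetone comes back to the route at 27.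

**Further compounds**

F1 | step 6 | racemic 4-bromo-3,3-dimethylcyclohexan-1-one | CC1(C)CC(=O)CCC1Br
F2 | step 11 | racemic trans ethyl 2-formyl-2-methyl-4-methylidenecyclopentane-1-carboxylate | C=C1CC(C)(C=O)C(C(=O)OCC)C1
F3 | step 11 | ethyl (1S,2S)-2-[(3aR,7aR)-1,3-dimethyloctahydro-1H-benzimidazol-2-yl]-2-methyl-4-methylidenecyclopentane-1-carboxylate | CN1[C@@H]2CCCC[C@H]2N(C)C1[C@@]3(C)CC(=C)C[C@@H]3C(=O)OCC
F4 | step 15 | 2-[(1S,2S)-2-(dibromomethyl)-2-methyl-4-methylidenecyclopentyl]-2-(2-iodoethyl)-1,3-dioxolane | C=C1C[C@](C)(C(Br)Br)[C@@H](C2(CCI)OCCO2)C1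
F5 | step 15 | ethylene ketal of (3aS,7aS)-7,7-dibromo-7a-methyl-2-methylideneoctahydro-4H-inden-4-one | C=C1C[C@]2(C)C(Br)(Br)CCC3(OCCO3)[C@H]2C1
F6 | step 15 | ethylene ketal of (3aS,7S,7aS)-7-bromo-7a-methyl-2-methylideneoctahydro-4H-inden-4-one | C=C1C[C@]2(C)[C@@H](Br)CCC3(OCCO3)[C@H]2C1
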